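Readings and results stem from a simulated flask from invented constants; the scatter is artificial.

The south-east run had made 12.1 mM of left-handed product at 10.0 s, about the 12 mM that saturated solution holds of gas. The west flask had made more, 13.1 mM. I assume that each product takes one gas. Then gas must keep entering a solution that started without it.

the same everywhere: gas 12 mM (held); free catalyst 10 mM

|  | left-handed substrate | right-handed substrate | remark |
|---|---|---|---|
| west | 0.069 M | 0.069 M | the very flask that is asked about, followed so far |
| south-east | 0.046 M | 0.046 M | run made earlier |
| flask | 0.069 M | 0.069 M |  |

- west (time / s: left-handed product / %, left-handed substrate / %): 10.0: 9.5, 37.3; 15.0: 15.0, 31.8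
- south-east (time / s: left-handed product / %, left-handed substrate / %): 10.0: 13.2, 32.4; 15.0: 20.0, 26.6; 25.0: 31.8, 15.8; 40.0: 43.5, 5.3; 60.0: 49.1, 0.5; 80.0: 50.1, 0.1

(standard deviation of a reading: 0.3 percentage points)

- free catalyst is single-handed; left-handed substrate and right-handed substrate are mirror images of each other, charged as a racemate, each of them at the stated concentration
- the numbers in the tables scatter by 0.3 percentage points (one standard deviation)
- at the start none of the gas is in solution
- what is bound to the catalyst counts as converted
- no earlier run changes the charge of free catalyst; that part of a forecast is a guess

* apparent order in free catalyst when 30% of the left-handed substrate and right-handed substrate together are converted (percent change of the rate of making left-handed product for one percent more free catalyst charged)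

Turn the question round: if the rate goes as catalyst times gas in solution, g, an order of one needs g to stay at saturation, c_sat, however much catalyst you charge. The west slope between 10.0 s and 15.0 s tests this:

v = 1.52 mM s⁻¹

D = v / c_sat = 0.126 s⁻¹

This D, the gas draw, is the rate of making left-handed product per saturation concentration. Let k_L, the volumetric mass-transfer coefficient, set the supply k_L(c_sat − g). With g steady and the bound share of catalyst held, rate goes as catalyst times g, and the order n is:

n = g / c_sat = 1 − D / k_L

So an order of one needs k_L far above D. I read no k_L from these readings, but my reckoning puts n below one, and D counts left-handed product only, so any further draw on gas lowers this estimate of n. The forecast differs, at 1.07: “Rate is therefore first order in charged catalyst.”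

    free catalyst + left-handed substrate ⇌ catalyst intermediate A (K = 35.0 M⁻¹, k = 430 M⁻¹ s⁻¹)
    free catalyst + right-handed substrate ⇌ catalyst intermediate B (K = 22.0 M⁻¹, k = 35.0 M⁻¹ s⁻¹)
    partner + catalyst intermediate A → free catalyst + left-handed product (k = 48.0 M⁻¹ s⁻¹)
    partner + catalyst intermediate B → free catalyst + right-handed product (k = 19.0 M⁻¹ s⁻¹)
    gas ⇌ partner, rate k5*(csat - [partner]) (kL = 0.420 s⁻¹)

The flask gives 0.65, less than the forecast. At 0.200 min in the flask the partner, the gas in solution, stood at 0.00733 M, which is 61.1% of saturation. Taking k_L as the constant of passage of gas into partner, 0.42 s⁻¹, the west gas draw gives an estimate of n above that order, of 0.700.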